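The constants were set for the occasion; the flask was simulated.

**Two exits.** Partner is contested. I asked which order of addition leaves most of it for substrate.

| flask | substrate | partner | time | remark |
|---|---|---|---|---|
| gamma | 0.050 M | 0.0650 M | 80 min | everything together at the start |
| epsilon | 0.050 M (fed, over 15 min) | 0.0650 M | 80 min | all else is in the flask from the start; the feed brings no volume worth counting |
| theta | 0.050 M | 0.0650 M (fed, over 15 min) | 80 min | all else is in the flask from the start; the feed brings no volume worth counting |

    2 partner → homo dimer (k1 = 0.0107 L mol⁻¹ s⁻¹)
    substrate + partner → product + released group (k2 = 0.00737 L mol⁻¹ s⁻¹)
    partner → decomposed reagent (k3 = 8.78 × 10⁻⁵ s⁻¹)

- the flask with the highest amount of product, in percent of the substrate charged ("all alike" if they lie within 1.5 percentage points) (gamma / epsilon / theta / all alike)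
- final product, as a percentage of the substrate charged, in gamma
- final product, as a percentage of the substrate charged, in epsilon
- final product, as a percentage of the substrate charged, in theta

- a step written with two of one species runs at k times the square of its concentration and takes two of it each time
- run time (gamma): 80 min

**The split.** My measure was the split, a selectivity factor: the product step's constant times [substrate], over 2 times the dimer step's constant times [partner], taken at the charges 0.265. Its neutral value is 1, where both exits run evenly, so at the start of gamma, with everything together, partner goes to homo dimer faster than to product. The decomposition runs slower than dimerisation at the charge, so I set it aside. With the split frozen, product takes 20.9% of the partner spent, which, if the whole partner charge were spent by these two exits, gives an estimate of 27.2% of the substrate charged in gamma. I took that as low, expecting [partner] to fall faster than [substrate] and the split to climb.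

**Turned round.** For epsilon to beat theta, holding substrate back would have to raise the split, yet [substrate] stands on top of it, while holding partner back in theta shrinks the bottom. Partner's half-life by dimerisation at its charge is 12.0 min, shorter than the 15 min feed, so in epsilon partner dimerises heavily while substrate is still arriving. I ranked theta first, gamma next and epsilon last.

**The result.** The forecast, reasoning that a slow partner feed “reduces dimerisation”, named theta and gave 38.5% for gamma, 29.7% for epsilon and 41.1% for theta. The flasks gave 38.5% in gamma, 29.7% in epsilon and 40.9% in theta, so theta stood highest and gamma lay above my frozen figure. Over the first 15 min, theta averaged 0.0472 M substrate and 0.0247 M partner, and these means put the split at 0.657 in theta, against 0.200 from epsilon's means. A neighbour of epsilon charged with 0.020 M substrate has a charge split of 0.106, and after 80.0 min its released group over 2 times its homo dimer reads 0.150, against 0.360 in epsilon.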